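The runs were generated by integration for substances that don't exist, and the scatter is random.

We follow E.

the same everywhere: E 0.016 M; X 2.3 mM (held)
- red: L 15 mol%; the very flask that is asked about, followed so far
- violet: L 22 mol%; run made earlier
- flask: L 15 mol%; time 5.0 min

red run (percent of the E charged)

| time / min | E / % | Q / % |
|---|---|---|
| 0.200 | 75.5 | 7.8 |
| 0.333 | 62.7 | 11.2 |
| 0.500 | 52.8 | 16.3 |
| 0.667 | 45.4 | 19.8 |
| 1.00 | 35.2 | 24.6 |
| 1.50 | 26.6 | 27.8 |
| 2.50 | 18.2 | 31.4 |

violet run (percent of the E charged)

| time / s | E / % | Q / % |
|---|---|---|
| 10.0 | 78.3 | 7.7 |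
| 15.0 | 69.8 | 11.0 |
| 20.0 | 62.9 | 13.7 |
| 30.0 | 52.0 | 17.3 |
| 50.0 | 38.6 | 23.6 |
| 80.0 | 28.5 | 29.3 |
| 120 | 19.8 | 30.8 |

(scatter of a reading: 0.5 percentage points)

* which holds at 5.0 min: what has brought the reaction to rest, or that it has not come to rest (it is still moving / forward and back rates have come level / no working catalyst is left / all of E has reacted)
* conversion of E at 5.0 min
* amount of Q at 5.0 min, in percent of the E charged

- at the start none of X is in solution
- the reaction counts as stopped when no species that holds the E changes by six tenths of a point or more over the second half of the time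

1. The violet run holds L at 22 mol%, against 15 mol% in the red run. Yet at 0.500 min the red run shows E at 52.8% and the violet run 52.0%. Those readings differ by 0.8 percentage points, with a scatter of 0.5 points on each. A loss of E carried by L should show that extra charge.

2. At 2.50 min the red run has lost 81.8% of its E and shows 31.4% as Q. The Q share (selectivity) is 0.384. So the larger part of the loss, 0.616, leaves by a route we do not read.

3. We test cE as the concentration that sets the order. In the red run, the ratio of the charge to cE rises at 1.77 min⁻¹ from 1.00 min to 2.50 min. We call this the second-order slope s, the rise per minute of charge over cE. Before 1.00 min it rose at 1.90 min⁻¹, close to s. So the red run's loss of E reads as second order in cE over these times.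

4. Carrying s to 5.0 min, we reckon E at 10.1%, a conversion of 89.9%. By this reckoning E falls 8.1 points over the second half, against the stopping mark of 0.6 points, so we say the flask is still moving. At share w, Q comes to 34.5%.

5. The forecast gives conversion 89% and Q 34.5%. It says it is still moving, since “E still falls well over 0.6 points”. Its conversion lies below ours.

6. The flask gives: it is still moving, conversion 90.3%, Q 34.2%. To move the answer for Q by 5 points from this flask's, L has to go down to 7.4 mol% or up to 44 mol%, all other amounts and the time held. Starting from this flask's 17.6% of E at 2.50 min, s gives E 9.89% at 5.00 min, and this flask holds 9.69%.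

    X ⇌ Z, rate k1*(csat - [Z]) (kL = 0.140 s⁻¹)
    E + Z + L → L + Q (k = 5800 L² mol⁻² s⁻¹)
    2 E → J (k = 0.580 L mol⁻¹ s⁻¹)
    2 L → G (k = 18.0 L mol⁻¹ s⁻¹)

7. For the neighbour flask, the same charge left until 12 min, s gives E 4.48%. The computed neighbour flask holds 4.33%, a conversion of 95.7%.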